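**Retrosynthetic overview**

1. Target 22 is (3R,6R)-3-hydroxy-8'-apo-ε-caroten-8'-ol; carotenoid locants are used in the text: ring C1 = C(CH3)2, C2 = CH2, C3 = CHOH, C4 = CH=, C5 = C(CH3)=, C6 = CH carrying chain carbon C7.
2. Chain: C8' ester to alcohol last; C11=C12 by Wittig reaction of ring C15 phosphonium salt 15 with C15 aldehyde ester 20 (from C10 dialdehyde 19 and C5 phosphonate 18); C9–C11 by vinyl addition and allylic transposition; C7=C8 by Wittig reaction of ring aldehyde 11.
3. Ring (the only ring, closed once, in step 3): the allylic alcohol C3–OH/C4=C5(CH3) is a reduced cyclohex-2-enone in which the carbonyl carbon C3 and the methyl-bearing β-carbon C5 stand 1,3. It is flanked by C2 (CH2) and by C6, whose only exocyclic carbon C7 can be a carbonyl group next to the gem-dimethyl carbon C1. Hence C2–C3(O)–C4=C5(CH3) is a 1-methoxy-3-siloxydiene and C1(CH3)2=C6–C7(=O) a 3-methylbut-2-enoyl unit.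
4. A Lewis-acid-promoted stepwise [4+2] of these two acyclic pieces forms C1–C2 and C5–C6 together. It creates quaternary C1, the C4=C5 enone and the C6 stereocentre (oxazolidinone auxiliary on C7); C3 is then set trans to C6 by CBS reduction.

Key step: step 3

**Route**

Step 1
Reactants: 1 (3E)-4-methoxypent-3-en-2-one
Product: 2 tert-butyl{[(3E)-4-methoxypenta-1,3-dien-2-yl]oxy}dimethylsilane
Conditions: LiN(iPr)2 (LDA), THF, −78 °C; then TBSCl, DMPU, −78 °C → rt
Reagents that add atoms: tert-butyldimethylsilyl chloride, CC(C)(C)[Si](C)(C)Cl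
Why: Kinetic deprotonation of the vinylogous ester at the acetyl methyl group gives the cross-conjugated lithium dienolate, whose O-silylation (silyl enol ether formation) should give the 1-methoxy-3-siloxydiene; no stereocentre is formed.

Step 2
Reactants: 3 (4S)-4-benzyloxazolidin-2-one; 4 3-methylbut-2-enoyl chloride
Product: 5 (4S)-4-benzyl-3-(3-methylbut-2-enoyl)oxazolidin-2-one
Conditions: n-BuLi, THF, −78 °C; then 4, −78 → 0 °C
Reagents that add atoms: none
Why: N-acylation of the lithiated oxazolidinone by the acid chloride is standard imide formation; the auxiliary stereocentre comes from the chiral pool and is not touched.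

Step 3
Reactants: 2 tert-butyl{[(3E)-4-methoxypenta-1,3-dien-2-yl]oxy}dimethylsilane; 5 (4S)-4-benzyl-3-(3-methylbut-2-enoyl)oxazolidin-2-one
Product: 7 (4S)-4-benzyl-3-[(1R)-2,6,6-trimethyl-4-oxocyclohex-2-ene-1-carbonyl]oxazolidin-2-one, via silyl enol ether cycloadduct 6 (not isolated)
Conditions: Me2AlCl (1.5 equiv), CH2Cl2, −78 °C; 2 (1.5 equiv), −78 → −30 °C; then 1 M HCl, THF, 0 °C
Reagents that add atoms: none
Why: Proposed new method: Me2AlCl chelates the two imide carbonyls of 5 (s-cis enoyl group), the CH2 terminus of diene 2 adds to the β,β-dimethyl carbon in a Mukaiyama–Michael step (C1–C2, quaternary but not stereogenic), and the resulting chelated (Z)-aluminium enolate closes onto the methyl-bearing terminus of the 1-methoxy-3-siloxyallyl cation (C5–C6), which amounts to a stepwise Lewis-acid-promoted Diels–Alder reaction, after which aqueous acid removes methanol and the silyl group from 6 and unveils the C4=C5 enone. The closest known reaction types are the dialkylaluminium-chloride-promoted Diels–Alder reactions of chelated N-enoyl oxazolidinones (shown for β-unsubstituted and β-monosubstituted enoyl groups) and the aluminium-Lewis-acid-promoted cycloadditions of 2-siloxydienes to β,β-disubstituted enones that build adjacent fully substituted carbons; their combination on a β,β-dimethyl imide and a diene with a fully substituted terminus is what is new. The six-membered ring closes by attack of the enolate carbon on the oxocarbenium carbon C5 (6-exo-trig with regard to the C=O+ unit, enolate C=C outside the ring), the second bond of a formal [4+2] cycloaddition. The only stereocentre that survives, C6, is set by the (S)-benzyl group of the auxiliary, which covers one face of the chelated enolate so that C5 bonds to the opposite face, as in alkylations of such imide enolates, and this should give the (R) configuration; the transient centre at C5 is erased by the elimination. The step needs 1,4- instead of 1,2-addition (secured by the imide, activated as a cationic chelate), attack through the CH2 terminus of the diene (secured by the 3-siloxy and 1-methoxy donors) and a configurationally stable C6 in the product (the acyl group sits pseudoaxial next to the gem-dimethyl carbon and allylic strain in the imide disfavours enolisation).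

Step 4
Reactants: 7 (4S)-4-benzyl-3-[(1R)-2,6,6-trimethyl-4-oxocyclohex-2-ene-1-carbonyl]oxazolidin-2-one
Product: 8 (4S)-4-benzyl-3-[(1R,4R)-4-hydroxy-2,6,6-trimethylcyclohex-2-ene-1-carbonyl]oxazolidin-2-one
Conditions: (S)-2-methyl-CBS-oxazaborolidine (20 mol %), catecholborane, toluene/CH2Cl2, −78 °C; MeOH quench
Reagents that add atoms: none
Why: Corey–Bakshi–Shibata reduction, in which the (S)-oxazaborolidine treats the alkenyl arm C4=C5 as the large group and should deliver hydride to the face that gives the (3R)-allylic alcohol, trans to the C6 acyl group; this is also the face anti to the axial C1 methyl group, and catecholborane at low temperature leaves the imide and the alkene untouched.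

Step 5
Reactants: 8 (4S)-4-benzyl-3-[(1R,4R)-4-hydroxy-2,6,6-trimethylcyclohex-2-ene-1-carbonyl]oxazolidin-2-one
Product: 9 (4S)-4-benzyl-3-[(1R,4R)-2,6,6-trimethyl-4-(triethylsilyloxy)cyclohex-2-ene-1-carbonyl]oxazolidin-2-one
Conditions: TESCl, imidazole, CH2Cl2, 0 °C → rt
Reagents that add atoms: chlorotriethylsilane, CC[Si](CC)(CC)Cl
Why: Silyl ether formation protects the allylic alcohol for the oxidation in step 7; the triethylsilyl group is chosen because it survives hydride, oxidant, ylide and Grignard reagent but is cleaved by the acidic methanol of step 10.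

Step 6
Reactants: 9 (4S)-4-benzyl-3-[(1R,4R)-2,6,6-trimethyl-4-(triethylsilyloxy)cyclohex-2-ene-1-carbonyl]oxazolidin-2-one
Product: 10 [(1R,4R)-2,6,6-trimethyl-4-(triethylsilyloxy)cyclohex-2-en-1-yl]methanol
Conditions: LiBH4, MeOH (1 equiv), THF, 0 °C
Reagents that add atoms: none
Why: Reductive cleavage of the N-acyl oxazolidinone by hydride attack at the exocyclic carbonyl should give the primary alcohol and return auxiliary 3; C6 is not enolised under these conditions.

Step 7
Reactants: 10 [(1R,4R)-2,6,6-trimethyl-4-(triethylsilyloxy)cyclohex-2-en-1-yl]methanol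
Product: 11 (1R,4R)-2,6,6-trimethyl-4-(triethylsilyloxy)cyclohex-2-ene-1-carbaldehyde
Conditions: Dess–Martin periodinane, NaHCO3, CH2Cl2, 0 °C → rt
Reagents that add atoms: none
Why: Dess–Martin oxidation under buffered, non-basic conditions should give the β,γ-unsaturated aldehyde without epimerisation at C6 or migration of the double bond into conjugation.

Step 8
Reactants: 11 (1R,4R)-2,6,6-trimethyl-4-(triethylsilyloxy)cyclohex-2-ene-1-carbaldehyde; 12 1-(triphenylphosphoranylidene)propan-2-one
Product: 13 (3E)-4-[(1R,4R)-2,6,6-trimethyl-4-(triethylsilyloxy)cyclohex-2-en-1-yl]but-3-en-2-one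
Conditions: 12 (1.5 equiv), toluene, 90 °C
Reagents that add atoms: none
Why: Wittig reaction with a stabilised, non-basic ylide should form C7=C8 with E geometry and leave the α-stereocentre C6 intact.

Step 9
Reactants: 13 (3E)-4-[(1R,4R)-2,6,6-trimethyl-4-(triethylsilyloxy)cyclohex-2-en-1-yl]but-3-en-2-one
Product: 14 (1E)-3-methyl-1-[(1R,4R)-2,6,6-trimethyl-4-(triethylsilyloxy)cyclohex-2-en-1-yl]penta-1,4-dien-3-ol (both carbinol epimers)
Conditions: CH2=CHMgBr, THF, −40 → 0 °C; aq. NH4Cl
Reagents that add atoms: vinylmagnesium bromide, C=C[Mg]Br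
Why: Grignard 1,2-addition to the enone carbonyl gives the tertiary bis-allylic alcohol; its new carbinol centre forms without control but is destroyed in step 10.

Step 10
Reactants: 14 (1E)-3-methyl-1-[(1R,4R)-2,6,6-trimethyl-4-(triethylsilyloxy)cyclohex-2-en-1-yl]penta-1,4-dien-3-ol
Product: 15 [(2E,4E)-5-[(1R,4R)-4-hydroxy-2,6,6-trimethylcyclohex-2-en-1-yl]-3-methylpenta-2,4-dien-1-yl]triphenylphosphonium bromide
Conditions: PPh3·HBr (1.2 equiv), MeOH, 0 °C → rt; crystallisation from EtOAc
Reagents that add atoms: triphenylphosphine hydrobromide, [Br-].c1ccc(cc1)[PH+](c1ccccc1)c1ccccc1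
Why: Acid-induced allylic transposition (ionisation of the tertiary bis-allylic alcohol to a pentadienyl cation and capture by PPh3 at the unhindered terminus, the usual route to C15 Wittig salts) should give the conjugated (2E,4E) salt, while the acidic methanol removes the triethylsilyl ether; the secondary ring alcohol ionises far more slowly, so C3 should keep its configuration.

Step 11
Reactants: 16 ethyl (2E)-2-methylbut-2-enoate (ethyl tiglate)
Product: 17 ethyl (2E)-4-bromo-2-methylbut-2-enoate
Conditions: NBS, AIBN (cat.), PhCF3, reflux; distillation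
Reagents that add atoms: N-bromosuccinimide, O=C1CCC(=O)N1Br
Why: Wohl–Ziegler allylic bromination at the γ-methyl group through the delocalised allyl radical should give the (E)-γ-bromo ester as the main isomer.

Step 12
Reactants: 17 ethyl (2E)-4-bromo-2-methylbut-2-enoate
Product: 18 ethyl (2E)-4-(diethoxyphosphoryl)-2-methylbut-2-enoate
Conditions: P(OEt)3, neat, 120 °C, EtBr distilled off
Reagents that add atoms: triethyl phosphite, CCOP(OCC)OCC
Why: Michaelis–Arbuzov reaction of the primary allylic bromide gives the vinylogous phosphonate with retention of the E double bond.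

Step 13
Reactants: 18 ethyl (2E)-4-(diethoxyphosphoryl)-2-methylbut-2-enoate; 19 (2E,4E,6E)-2,7-dimethylocta-2,4,6-trienedial
Product: 20 ethyl (2E,4E,6E,8E,10E)-2,6,11-trimethyl-12-oxododeca-2,4,6,8,10-pentaenoate
Conditions: NaH, THF, 0 °C; anion added slowly to 19 (2.5 equiv), THF, 0 °C → rt
Reagents that add atoms: none
Why: Horner–Wadsworth–Emmons reaction of the stabilised vinylogous phosphonate anion forms C11'=C12' with E geometry; slow addition to excess symmetrical dialdehyde should favour mono-olefination, and unreacted 19 is recovered.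

Step 14
Reactants: 15 [(2E,4E)-5-[(1R,4R)-4-hydroxy-2,6,6-trimethylcyclohex-2-en-1-yl]-3-methylpenta-2,4-dien-1-yl]triphenylphosphonium bromide; 20 ethyl (2E,4E,6E,8E,10E)-2,6,11-trimethyl-12-oxododeca-2,4,6,8,10-pentaenoate
Product: 21 ethyl (2E,4E,6E,8E,10E,12E,14E,16E)-17-[(1R,4R)-4-hydroxy-2,6,6-trimethylcyclohex-2-en-1-yl]-2,6,11,15-tetramethylheptadeca-2,4,6,8,10,12,14,16-octaenoate
Conditions: NaOEt, EtOH/CH2Cl2, 0 °C → rt; then reflux in EtOH (Z → E isomerisation); crystallisation
Reagents that add atoms: none
Why: Wittig reaction of the semi-stabilised polyenyl ylide with the polyenal forms C11=C12 (the standard C15 + aldehyde carotenoid coupling, tolerant of the free hydroxyl group); the hindered 11Z isomer formed alongside should isomerise thermally to the all-E ester, and ethoxide matches the ethyl ester.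

Step 15
Reactants: 21 ethyl (2E,4E,6E,8E,10E,12E,14E,16E)-17-[(1R,4R)-4-hydroxy-2,6,6-trimethylcyclohex-2-en-1-yl]-2,6,11,15-tetramethylheptadeca-2,4,6,8,10,12,14,16-octaenoate
Product: 22 (2E,4E,6E,8E,10E,12E,14E,16E)-17-[(1R,4R)-4-hydroxy-2,6,6-trimethylcyclohex-2-en-1-yl]-2,6,11,15-tetramethylheptadeca-2,4,6,8,10,12,14,16-octaen-1-ol
Conditions: i-Bu2AlH (3.5 equiv), CH2Cl2, −78 °C; aq. potassium sodium tartrate
Reagents that add atoms: none
Why: Hydride reduction of the conjugated ester by i-Bu2AlH gives the primary allylic alcohol by 1,2-reduction without touching the polyene or either stereocentre.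

**Compound list**

1 | (3E)-4-methoxypent-3-en-2-one | CO/C(C)=C/C(C)=O | starting material
2 | tert-butyl{[(3E)-4-methoxypenta-1,3-dien-2-yl]oxy}dimethylsilane | C=C(O[Si](C)(C)C(C)(C)C)/C=C(\C)OC | intermediate
3 | (4S)-4-benzyloxazolidin-2-one | O=C1N[C@@H](Cc2ccccc2)CO1 | starting material
4 | 3-methylbut-2-enoyl chloride | CC(C)=CC(Cl)=O | starting material
5 | (4S)-4-benzyl-3-(3-methylbut-2-enoyl)oxazolidin-2-one | CC(C)=CC(=O)N1[C@@H](Cc2ccccc2)COC1=O | intermediate
6 | (4S)-4-benzyl-3-[(1R)-4-(tert-butyldimethylsilyloxy)-2-methoxy-2,6,6-trimethylcyclohex-3-ene-1-carbonyl]oxazolidin-2-one (either configuration at the methoxy-bearing carbon) | COC1(C)C=C(O[Si](C)(C)C(C)(C)C)CC(C)(C)[C@H]1C(=O)N2[C@@H](Cc3ccccc3)COC2=O | intermediate (not isolated)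
7 | (4S)-4-benzyl-3-[(1R)-2,6,6-trimethyl-4-oxocyclohex-2-ene-1-carbonyl]oxazolidin-2-one | CC1=CC(=O)CC(C)(C)[C@H]1C(=O)N2[C@@H](Cc3ccccc3)COC2=O | intermediate
8 | (4S)-4-benzyl-3-[(1R,4R)-4-hydroxy-2,6,6-trimethylcyclohex-2-ene-1-carbonyl]oxazolidin-2-one | CC1=C[C@H](O)CC(C)(C)[C@H]1C(=O)N2[C@@H](Cc3ccccc3)COC2=O | intermediate
9 | (4S)-4-benzyl-3-[(1R,4R)-2,6,6-trimethyl-4-(triethylsilyloxy)cyclohex-2-ene-1-carbonyl]oxazolidin-2-one | CC1=C[C@H](O[Si](CC)(CC)CC)CC(C)(C)[C@H]1C(=O)N2[C@@H](Cc3ccccc3)COC2=O | intermediate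
10 | [(1R,4R)-2,6,6-trimethyl-4-(triethylsilyloxy)cyclohex-2-en-1-yl]methanol | CC1=C[C@H](O[Si](CC)(CC)CC)CC(C)(C)[C@H]1CO | intermediate
11 | (1R,4R)-2,6,6-trimethyl-4-(triethylsilyloxy)cyclohex-2-ene-1-carbaldehyde | CC1=C[C@H](O[Si](CC)(CC)CC)CC(C)(C)[C@H]1C=O | intermediate
12 | 1-(triphenylphosphoranylidene)propan-2-one | CC(=O)C=P(c1ccccc1)(c1ccccc1)c1ccccc1 | starting material
13 | (3E)-4-[(1R,4R)-2,6,6-trimethyl-4-(triethylsilyloxy)cyclohex-2-en-1-yl]but-3-en-2-one | CC1=C[C@H](O[Si](CC)(CC)CC)CC(C)(C)[C@H]1/C=C/C(C)=O | intermediate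
14 | (1E)-3-methyl-1-[(1R,4R)-2,6,6-trimethyl-4-(triethylsilyloxy)cyclohex-2-en-1-yl]penta-1,4-dien-3-ol (both carbinol epimers) | CC1=C[C@H](O[Si](CC)(CC)CC)CC(C)(C)[C@H]1/C=C/C(C)(O)C=C | intermediate
15 | [(2E,4E)-5-[(1R,4R)-4-hydroxy-2,6,6-trimethylcyclohex-2-en-1-yl]-3-methylpenta-2,4-dien-1-yl]triphenylphosphonium bromide | CC1=C[C@H](O)CC(C)(C)[C@H]1/C=C/C(C)=C/C[P+](c1ccccc1)(c1ccccc1)c1ccccc1.[Br-] | intermediate
16 | ethyl (2E)-2-methylbut-2-enoate | C/C=C(\C)C(=O)OCC | starting material
17 | ethyl (2E)-4-bromo-2-methylbut-2-enoate | BrC/C=C(\C)C(=O)OCC | intermediate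
18 | ethyl (2E)-4-(diethoxyphosphoryl)-2-methylbut-2-enoate | CCOC(=O)/C(C)=C/CP(=O)(OCC)OCC | intermediate
19 | (2E,4E,6E)-2,7-dimethylocta-2,4,6-trienedial | O=C/C(C)=C/C=C/C=C(\C)C=O | starting material
20 | ethyl (2E,4E,6E,8E,10E)-2,6,11-trimethyl-12-oxododeca-2,4,6,8,10-pentaenoate | CCOC(=O)/C(C)=C/C=C/C(C)=C/C=C/C=C(\C)C=O | intermediate
21 | ethyl (2E,4E,6E,8E,10E,12E,14E,16E)-17-[(1R,4R)-4-hydroxy-2,6,6-trimethylcyclohex-2-en-1-yl]-2,6,11,15-tetramethylheptadeca-2,4,6,8,10,12,14,16-octaenoate | CC1=C[C@H](O)CC(C)(C)[C@H]1/C=C/C(C)=C/C=C/C(C)=C/C=C/C=C(C)/C=C/C=C(\C)C(=O)OCC | intermediate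
22 | (2E,4E,6E,8E,10E,12E,14E,16E)-17-[(1R,4R)-4-hydroxy-2,6,6-trimethylcyclohex-2-en-1-yl]-2,6,11,15-tetramethylheptadeca-2,4,6,8,10,12,14,16-octaen-1-ol | CC1=C[C@H](O)CC(C)(C)[C@H]1/C=C/C(C)=C/C=C/C(C)=C/C=C/C=C(C)/C=C/C=C(\C)CO | target

**Step count and risks**

Total step count: 15. Longest linear sequence: 11 steps (steps 1, 3 to 10, 14 and 15; the branch through step 2 is equally long).

Steps most likely to fail:

Step 3 (proposed step). The conjugate addition to the fully substituted β-carbon may be slower than Lewis-acid-induced decomposition of diene 2, the sequence may stop after the first C–C bond, or the ring may close without facial control. The fallback uses known chemistry, builds the ring by a different annulation and sorts C6 by separation; it sets out from 3 and comes back at 7. Heating 3 with 2,2,6-trimethyl-4H-1,3-dioxin-4-one in xylene at 130 °C (acylation by the acylketene) should give (4S)-4-benzyl-3-(3-oxobutanoyl)oxazolidin-2-one F1. Robinson-type annulation of F1 with 4-methylpent-3-en-2-one (ZnCl2, toluene, reflux, water separator; Michael addition then aldol condensation, the known route from acetoacetates to 2,6,6-trimethyl-4-oxocyclohex-2-ene-1-carboxylates) should give 7 together with its C6 epimer (4S)-4-benzyl-3-[(1S)-2,6,6-trimethyl-4-oxocyclohex-2-ene-1-carbonyl]oxazolidin-2-one F2. The two diastereomers are separated by chromatography, and F2 is equilibrated through its dienolate (DBU, CH2Cl2) and separated again.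

Step 4. Facial selectivity may be poor if the catalyst does not override hydride entry on the face of the axial C1 methyl group, which leads to the 3,6-cis alcohol. The fallback uses inversion instead of direct reduction; it sets out from 7 and comes back at 8. The ketone is reduced under substrate control (NaBH4, CeCl3·7H2O, MeOH/THF, −78 °C, Luche reduction) and the cis alcohol (4S)-4-benzyl-3-[(1R,4S)-4-hydroxy-2,6,6-trimethylcyclohex-2-ene-1-carbonyl]oxazolidin-2-one F3 is separated. A Mitsunobu reaction with chloroacetic acid (PPh3, DIAD, toluene, 0 °C) inverts C3 and should give (1R,4R)-4-{[(4S)-4-benzyl-2-oxooxazolidin-3-yl]carbonyl}-3,5,5-trimethylcyclohex-2-en-1-yl chloroacetate F4. Thiourea and NaHCO3 in EtOH at 50 °C then remove the chloroacetyl group without touching the imide and give 8.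

Step 8. The hindered aldehyde may add the stabilised ylide slowly, and on prolonged heating it may epimerise at C6 or shift its double bond into conjugation. The fallback replaces the Wittig reaction by aldol addition and dehydration; it sets out from 11 and comes back at 13. Addition of the lithium enolate of acetone (LiN(iPr)2, acetone, THF, −78 °C), fast and non-equilibrating at this temperature, should give 4-hydroxy-4-[(1R,4R)-2,6,6-trimethyl-4-(triethylsilyloxy)cyclohex-2-en-1-yl]butan-2-one F5 (both carbinol epimers). Mesylation and elimination (MsCl, Et3N, then DBU, CH2Cl2, 0 °C), at a stage where C6 is no longer acidic, should give the (E)-enone 13.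

**Further compounds**

F1 | step 3 | (4S)-4-benzyl-3-(3-oxobutanoyl)oxazolidin-2-one | CC(=O)CC(=O)N1[C@@H](Cc2ccccc2)COC1=O
F2 | step 3 | (4S)-4-benzyl-3-[(1S)-2,6,6-trimethyl-4-oxocyclohex-2-ene-1-carbonyl]oxazolidin-2-one | CC1=CC(=O)CC(C)(C)[C@@H]1C(=O)N2[C@@H](Cc3ccccc3)COC2=O
F3 | step 4 | (4S)-4-benzyl-3-[(1R,4S)-4-hydroxy-2,6,6-trimethylcyclohex-2-ene-1-carbonyl]oxazolidin-2-one | CC1=C[C@@H](O)CC(C)(C)[C@H]1C(=O)N2[C@@H](Cc3ccccc3)COC2=O
F4 | step 4 | (1R,4R)-4-{[(4S)-4-benzyl-2-oxooxazolidin-3-yl]carbonyl}-3,5,5-trimethylcyclohex-2-en-1-yl chloroacetate | CC1=C[C@H](OC(=O)CCl)CC(C)(C)[C@H]1C(=O)N2[C@@H](Cc3ccccc3)COC2=O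
F5 | step 8 | 4-hydroxy-4-[(1R,4R)-2,6,6-trimethyl-4-(triethylsilyloxy)cyclohex-2-en-1-yl]butan-2-one (both carbinol epimers) | CC1=C[C@H](O[Si](CC)(CC)CC)CC(C)(C)[C@H]1C(O)CC(C)=O
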